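Ring B (C1–C4, C4a, C8a; tetralone numbering) is a β-hydroxy ketone whose C1=O/C2H2 unit is a ketene equivalent inserted between C3 and C8a. Disconnecting C2–C3 and C1–C8a leaves a 2-aryl-1,3-diketone carrying both aromatic halves. The key step treats its silyl enol ether with ethoxyacetylene under chiral hydrogen-bond-donor/silyl triflate catalysis: the ynol ether adds to the C3 terminus of a bis(silyloxy)allyl cation and the ketenium ion closes onto an ortho carbon of the symmetric 3,5-dioxygenated ring A, setting C3; C4, flanked by aryl and aroyl groups, equilibrates. Both halves come from one arylacetic ester.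

Key step: step 11

Remark: the 3-OH/4-aroyl cis isomer (3R,4S) is taken as the thermodynamically preferred epimer at the enolisable C4, so C4 is set by equilibration once C3 is fixed.

Step 1
Reactants: 1 methyl 2-(3,5-dihydroxyphenyl)acetate
Product: 2 methyl 2-[3,5-bis(benzyloxy)phenyl]acetate
Conditions: BnBr, K2CO3, DMF, rt
Reagents that add atoms: benzyl bromide BrCc1ccccc1
Why: Williamson ether synthesis on both phenols, the carbonate being too weak a base to touch the ester α-position.

Step 2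
Reactants: 2 methyl 2-[3,5-bis(benzyloxy)phenyl]acetate
Product: 3 2-[3,5-bis(benzyloxy)phenyl]-N-methoxy-N-methylacetamide
Conditions: MeNH(OMe)·HCl, i-PrMgCl, THF, −20 °C to 0 °C
Reagents that add atoms: N,O-dimethylhydroxylamine hydrochloride CNOC.Cl
Why: Aminolysis of the ester by the magnesium amide of N,O-dimethylhydroxylamine should give the Weinreb amide directly.

Step 3
Reactants: 3 2-[3,5-bis(benzyloxy)phenyl]-N-methoxy-N-methylacetamide
Product: 4 1-[3,5-bis(benzyloxy)phenyl]propan-2-one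
Conditions: MeMgBr, THF, 0 °C; aq. NH4Cl
Reagents that add atoms: methylmagnesium bromide C[Mg]Br
Why: Weinreb ketone synthesis, in which the chelated tetrahedral intermediate prevents a second addition.

Step 4
Reactants: 3 2-[3,5-bis(benzyloxy)phenyl]-N-methoxy-N-methylacetamide; 5 2,2,6-trimethyl-4H-1,3-dioxin-4-one
Product: 6 6-{3-[3,5-bis(benzyloxy)phenyl]-2-oxopropyl}-2,2-dimethyl-4H-1,3-dioxin-4-one
Conditions: LDA (2.2 equiv), THF, −78 °C; aq. NH4Cl
Reagents that add atoms: none
Why: Vinylogous Claisen-type acylation of the lithium dienolate of the dioxinone at its methyl carbon by the Weinreb amide, the second equivalent of base holding the product as its enolate.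

Step 5
Reactants: 6 6-{3-[3,5-bis(benzyloxy)phenyl]-2-oxopropyl}-2,2-dimethyl-4H-1,3-dioxin-4-one
Product: 7 6-[3,5-bis(benzyloxy)benzyl]-4-hydroxy-2H-pyran-2-one
Conditions: toluene, 110 °C
Reagents that add atoms: none
Why: Thermal retro-[4+2] loss of acetone gives an acylketene that is trapped by the enol oxygen of the side-chain ketone in a 6-ring closure, the usual dioxinone route to 4-hydroxy-2-pyrones.

Step 6
Reactants: 7 6-[3,5-bis(benzyloxy)benzyl]-4-hydroxy-2H-pyran-2-one
Product: 8 4-(benzyloxy)-6-[3,5-bis(benzyloxy)benzyl]-2H-pyran-2-one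
Conditions: BnOH, PPh3, diisopropyl azodicarboxylate (DIAD), THF, 0 °C to rt
Reagents that add atoms: benzyl alcohol OCc1ccccc1
Why: Mitsunobu reaction of the acidic 4-hydroxy-2-pyrone, which is expected to alkylate the 4-oxygen.

Step 7
Reactants: 8 4-(benzyloxy)-6-[3,5-bis(benzyloxy)benzyl]-2H-pyran-2-one
Product: 9 2,4-bis(benzyloxy)-6-{[4-(benzyloxy)-2-oxo-2H-pyran-6-yl]methyl}benzaldehyde
Conditions: POCl3, DMF, 0 °C to 40 °C; aq. NaOAc
Reagents that add atoms: N,N-dimethylformamide CN(C)C=O; water O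
Why: Vilsmeier–Haack formylation at the arene carbon ortho to the benzylic CH2 and para to a benzyloxy group, the site preferred in 3,5-dialkoxytoluenes, the alkoxypyrone being far less nucleophilic.

Step 8
Reactants: 9 2,4-bis(benzyloxy)-6-{[4-(benzyloxy)-2-oxo-2H-pyran-6-yl]methyl}benzaldehyde
Product: 10 2,4-bis(benzyloxy)-6-{[4-(benzyloxy)-2-oxo-2H-pyran-6-yl]methyl}benzoic acid
Conditions: NaClO2, NaH2PO4, 2-methyl-2-butene, t-BuOH/THF/H2O, rt
Reagents that add atoms: sodium chlorite [Na+].[O-]Cl=O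
Why: Pinnick oxidation of the aldehyde, with the alkene scavenger protecting the electron-rich rings from hypochlorous acid.

Step 9
Reactants: 10 2,4-bis(benzyloxy)-6-{[4-(benzyloxy)-2-oxo-2H-pyran-6-yl]methyl}benzoic acid; 4 1-[3,5-bis(benzyloxy)phenyl]propan-2-one
Product: 12 2-[3,5-bis(benzyloxy)phenyl]-1-(2,4-bis(benzyloxy)-6-{[4-(benzyloxy)-2-oxo-2H-pyran-6-yl]methyl}phenyl)butane-1,3-dione, via acid chloride 11 (not isolated)
Conditions: (COCl)2, DMF (cat.), CH2Cl2, 0 °C; then 4, MgBr2·OEt2, i-Pr2NEt, CH2Cl2, rt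
Reagents that add atoms: none
Why: Claisen-type C-acylation under soft enolisation, in which the arylacetone enolises towards its benzylic carbon and the magnesium enolate is acylated on carbon to give the 2-aryl-1,3-diketone as its chelate.

Step 10
Reactants: 12 2-[3,5-bis(benzyloxy)phenyl]-1-(2,4-bis(benzyloxy)-6-{[4-(benzyloxy)-2-oxo-2H-pyran-6-yl]methyl}phenyl)butane-1,3-dione
Product: 13 2-[3,5-bis(benzyloxy)phenyl]-1-(2,4-bis(benzyloxy)-6-{[4-(benzyloxy)-2-oxo-2H-pyran-6-yl]methyl}phenyl)-3-(triethylsilyloxy)but-2-en-1-one (double-bond isomers)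
Conditions: Et3SiOTf, Et3N, CH2Cl2, −78 °C
Reagents that add atoms: triethylsilyl trifluoromethanesulfonate CC[Si](CC)(CC)OS(=O)(=O)C(F)(F)F
Why: O-silylation of the enolised 1,3-diketone on the less hindered acetyl-side oxygen gives the 3-silyloxy enone, and either regio- or geometric isomer would converge on the same bis(silyloxy)allyl cation.

Step 11
Reactants: 13 2-[3,5-bis(benzyloxy)phenyl]-1-(2,4-bis(benzyloxy)-6-{[4-(benzyloxy)-2-oxo-2H-pyran-6-yl]methyl}phenyl)-3-(triethylsilyloxy)but-2-en-1-one; 14 ethoxyacetylene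
Product: 16 (3R,4S)-6,8-bis(benzyloxy)-4-(2,4-bis(benzyloxy)-6-{[4-(benzyloxy)-2-oxo-2H-pyran-6-yl]methyl}benzoyl)-3-hydroxy-3-methyl-3,4-dihydronaphthalen-1(2H)-one, via cyclic ethyl enol ether 15 (not isolated)
Conditions: 3-{[3,5-bis(trifluoromethyl)phenyl]amino}-4-({(2S)-3,3-dimethyl-1-oxo-1-[(2R)-2-(phenanthren-9-yl)pyrrolidin-1-yl]butan-2-yl}amino)cyclobut-3-ene-1,2-dione or its enantiomer (10 mol%), Et3SiOTf (10 mol%), 14 (3 equiv), t-BuOMe, −78 °C; then HF·pyridine, THF/H2O, 0 °C
Reagents that add atoms: water O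
Why: Proposed new method: squaramide-bound Et3SiOTf silylates the aroyl oxygen of 13 to give a 2-aryl-1,3-bis(silyloxy)allyl cation paired with the chiral squaramide–triflate anion, the nucleophilic CH carbon of 14 adds to its methyl-bearing terminus (C2–C3 bond), and the ketenium ion so formed is captured by an ortho carbon of ring A (C1–C8a bond), the proton released then desilylating the remaining enol silane and returning Et3SiOTf. The closest known reaction types are enantioselective additions of pi-nucleophiles to silyloxyallyl and oxocarbenium cations under hydrogen-bond-donor/silyl triflate co-catalysis, Prins-type additions of ynol ethers to activated carbonyl groups, and acid-promoted ketenium–arene cyclisations of ynol ethers that give 1-tetralone enol ethers. Ring B is closed by a 6-ring Friedel–Crafts attack on the digonal ketenium carbon (6-endo mode), and because ring A is symmetric only its two equivalent ortho positions can reach that carbon, so no regioisomer is possible. C3 is set in the intermolecular C–C bond formation by the chiral anion, which blocks one face of the planar cation (the antipode of the squaramide that gives 3R is chosen in a short screen), whereas C4 is planar in that step and is set later by equilibration to the epimer with the aroyl group trans to the methyl group and hydrogen-bonded to the 3-OH. The step needs addition at the methyl-bearing and not the aryl-bearing terminus, secured by the two ortho substituents of the aroyl ring, and arene capture of the ketenium ion in place of 4-ring closure (oxetene or cyclobutene), secured by the silyl cap on the C3 oxygen, the fully substituted C4 and the high nucleophilicity of the dialkoxyarene. Hydrolysis in the work-up converts the ethyl enol ether into the C1 ketone and frees the tertiary alcohol.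

Step 12
Reactants: 16 (3R,4S)-6,8-bis(benzyloxy)-4-(2,4-bis(benzyloxy)-6-{[4-(benzyloxy)-2-oxo-2H-pyran-6-yl]methyl}benzoyl)-3-hydroxy-3-methyl-3,4-dihydronaphthalen-1(2H)-one
Product: 17 (3R,4S)-4-(2,4-dihydroxy-6-{[4-hydroxy-2-oxo-2H-pyran-6-yl]methyl}benzoyl)-3,6,8-trihydroxy-3-methyl-3,4-dihydronaphthalen-1(2H)-one
Conditions: H2 (1 atm), Pd/C (10%), EtOAc/MeOH, rt
Reagents that add atoms: none
Why: Catalytic hydrogenolysis of the six benzyl ethers under neutral conditions should leave the acid- and base-sensitive tertiary aldol, the aryl ketones, the pyrone and both stereocenters untouched.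

Compound list
1 | methyl 2-(3,5-dihydroxyphenyl)acetate | COC(=O)Cc1cc(O)cc(O)c1 | starting material
2 | methyl 2-[3,5-bis(benzyloxy)phenyl]acetate | COC(=O)Cc1cc(OCc2ccccc2)cc(OCc2ccccc2)c1 | intermediate
3 | 2-[3,5-bis(benzyloxy)phenyl]-N-methoxy-N-methylacetamide | CON(C)C(=O)Cc1cc(OCc2ccccc2)cc(OCc2ccccc2)c1 | intermediate
4 | 1-[3,5-bis(benzyloxy)phenyl]propan-2-one | CC(=O)Cc1cc(OCc2ccccc2)cc(OCc2ccccc2)c1 | intermediate
5 | 2,2,6-trimethyl-4H-1,3-dioxin-4-one | CC1=CC(=O)OC(C)(C)O1 | starting material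
6 | 6-{3-[3,5-bis(benzyloxy)phenyl]-2-oxopropyl}-2,2-dimethyl-4H-1,3-dioxin-4-one | O=C(Cc1cc(OCc2ccccc2)cc(OCc2ccccc2)c1)CC1=CC(=O)OC(C)(C)O1 | intermediate
7 | 6-[3,5-bis(benzyloxy)benzyl]-4-hydroxy-2H-pyran-2-one | O=c1cc(O)cc(Cc2cc(OCc3ccccc3)cc(OCc3ccccc3)c2)o1 | intermediate
8 | 4-(benzyloxy)-6-[3,5-bis(benzyloxy)benzyl]-2H-pyran-2-one | O=c1cc(OCc2ccccc2)cc(Cc2cc(OCc3ccccc3)cc(OCc3ccccc3)c2)o1 | intermediate
9 | 2,4-bis(benzyloxy)-6-{[4-(benzyloxy)-2-oxo-2H-pyran-6-yl]methyl}benzaldehyde | O=Cc1c(OCc2ccccc2)cc(OCc2ccccc2)cc1Cc1cc(OCc2ccccc2)cc(=O)o1 | intermediate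
10 | 2,4-bis(benzyloxy)-6-{[4-(benzyloxy)-2-oxo-2H-pyran-6-yl]methyl}benzoic acid | OC(=O)c1c(OCc2ccccc2)cc(OCc2ccccc2)cc1Cc1cc(OCc2ccccc2)cc(=O)o1 | intermediate
11 | 2,4-bis(benzyloxy)-6-{[4-(benzyloxy)-2-oxo-2H-pyran-6-yl]methyl}benzoyl chloride | ClC(=O)c1c(OCc2ccccc2)cc(OCc2ccccc2)cc1Cc1cc(OCc2ccccc2)cc(=O)o1 | intermediate
12 | 2-[3,5-bis(benzyloxy)phenyl]-1-(2,4-bis(benzyloxy)-6-{[4-(benzyloxy)-2-oxo-2H-pyran-6-yl]methyl}phenyl)butane-1,3-dione (keto and enol forms) | CC(=O)C(c1cc(OCc2ccccc2)cc(OCc2ccccc2)c1)C(=O)c1c(OCc2ccccc2)cc(OCc2ccccc2)cc1Cc1cc(OCc2ccccc2)cc(=O)o1 | intermediate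
13 | 2-[3,5-bis(benzyloxy)phenyl]-1-(2,4-bis(benzyloxy)-6-{[4-(benzyloxy)-2-oxo-2H-pyran-6-yl]methyl}phenyl)-3-(triethylsilyloxy)but-2-en-1-one (double-bond isomers) | CC(O[Si](CC)(CC)CC)=C(c1cc(OCc2ccccc2)cc(OCc2ccccc2)c1)C(=O)c1c(OCc2ccccc2)cc(OCc2ccccc2)cc1Cc1cc(OCc2ccccc2)cc(=O)o1 | intermediate
14 | ethoxyacetylene | C#COCC | starting material
15 | (3R)-6,8-bis(benzyloxy)-4-(2,4-bis(benzyloxy)-6-{[4-(benzyloxy)-2-oxo-2H-pyran-6-yl]methyl}benzoyl)-1-ethoxy-3-methyl-3-(triethylsilyloxy)-3,4-dihydronaphthalene (tetralone numbering; C4 epimers) | CCOC1=C[C@@](C)(O[Si](CC)(CC)CC)C(C(=O)c2c(OCc3ccccc3)cc(OCc3ccccc3)cc2Cc2cc(OCc3ccccc3)cc(=O)o2)c2cc(OCc3ccccc3)cc(OCc3ccccc3)c12 | intermediate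
16 | (3R,4S)-6,8-bis(benzyloxy)-4-(2,4-bis(benzyloxy)-6-{[4-(benzyloxy)-2-oxo-2H-pyran-6-yl]methyl}benzoyl)-3-hydroxy-3-methyl-3,4-dihydronaphthalen-1(2H)-one | C[C@@]1(O)CC(=O)c2c(OCc3ccccc3)cc(OCc3ccccc3)cc2[C@@H]1C(=O)c1c(OCc2ccccc2)cc(OCc2ccccc2)cc1Cc1cc(OCc2ccccc2)cc(=O)o1 | intermediate
17 | (3R,4S)-4-(2,4-dihydroxy-6-{[4-hydroxy-2-oxo-2H-pyran-6-yl]methyl}benzoyl)-3,6,8-trihydroxy-3-methyl-3,4-dihydronaphthalen-1(2H)-one | C[C@@]1(O)CC(=O)c2c(O)cc(O)cc2[C@@H]1C(=O)c1c(O)cc(O)cc1Cc1cc(O)cc(=O)o1 | target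

Total step count: 12. Longest linear sequence: 11 steps (1, 2, 3, 6, 7, 8, 9, 10, 12, 13, 16, 17).

Steps most likely to fail

Step 11 (Proposed new method) carries the most risk. The ketenium ion may be captured by the silyl ether oxygen or by the enol silane carbon (4-ring closure, carbonyl–alkyne metathesis) before the arene attacks. The ynol ether may add to the silylated pyrone. The chiral anion may discriminate the two faces of the acyclic cation poorly. The tertiary silyloxy group may ionise, with aromatisation of ring B. The fallback builds ring B stepwise with known reactions, setting out from 4 and 11 and returning at 16. Ketone 4 is brominated at the ring carbon ortho to the side chain (NBS, MeCN, 0 °C) to give 1-[2-bromo-3,5-bis(benzyloxy)phenyl]propan-2-one F1. This is C-acylated with acid chloride 11 under the conditions of step 9 to give 2-[2-bromo-3,5-bis(benzyloxy)phenyl]-1-(2,4-bis(benzyloxy)-6-{[4-(benzyloxy)-2-oxo-2H-pyran-6-yl]methyl}phenyl)butane-1,3-dione F2. Stille coupling with tributyl(1-ethoxyvinyl)stannane (Pd(PPh3)4, CuI, CsF, DMF, 45 °C) should give the 2-(1-ethoxyvinyl)aryl diketone F3. Aqueous oxalic acid in THF should then give the 2-acetylaryl diketone F4. Ring B is closed by an intramolecular aldol addition of the aryl methyl ketone enol to the acetyl group of the 1,3-dione unit, catalysed by 3,3'-bis(2,4,6-triisopropylphenyl)-1,1'-binaphthyl-2,2'-diyl hydrogen phosphate (one enantiomer, of the sense that gives 3R; toluene, rt), a known type of enantioselective aldolisation onto 1,3-diones, to give 16. Material of insufficient enantiomeric purity would be upgraded by chromatography on a chiral stationary phase.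

Step 9 may suffer from O-acylation of the enolate in place of C-acylation and from slow reaction of the di-ortho-substituted acid chloride. The fallback sets out from 4 and aldehyde 9 and returns at 12, bypassing step 8. The lithium enolate of 4 (LDA, THF, −78 °C, formed at the benzylic carbon) adds to 9 to give 3-[3,5-bis(benzyloxy)phenyl]-4-(2,4-bis(benzyloxy)-6-{[4-(benzyloxy)-2-oxo-2H-pyran-6-yl]methyl}phenyl)-4-hydroxybutan-2-one F5 as a mixture of diastereomers. Dess–Martin periodinane (NaHCO3, CH2Cl2, rt) then oxidises the β-hydroxy ketone to diketone 12.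

Step 12 may suffer from over-reduction of the pyrone ring or of the aryl ketones during the six-fold debenzylation, and from dehydration of the tertiary aldol to the naphthol on the catalyst support. The fallback sets out from 16 and ends at 17 without new compounds: non-reductive debenzylation with BCl3 and pentamethylbenzene as cation scavenger (CH2Cl2, −78 °C), quenched cold with methanol.

Further compounds
F1 | step 11 | 1-[2-bromo-3,5-bis(benzyloxy)phenyl]propan-2-one | CC(=O)Cc1cc(OCc2ccccc2)cc(OCc2ccccc2)c1Br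
F2 | step 11 | 2-[2-bromo-3,5-bis(benzyloxy)phenyl]-1-(2,4-bis(benzyloxy)-6-{[4-(benzyloxy)-2-oxo-2H-pyran-6-yl]methyl}phenyl)butane-1,3-dione | CC(=O)C(c1cc(OCc2ccccc2)cc(OCc2ccccc2)c1Br)C(=O)c1c(OCc2ccccc2)cc(OCc2ccccc2)cc1Cc1cc(OCc2ccccc2)cc(=O)o1
F3 | step 11 | 2-[3,5-bis(benzyloxy)-2-(1-ethoxyvinyl)phenyl]-1-(2,4-bis(benzyloxy)-6-{[4-(benzyloxy)-2-oxo-2H-pyran-6-yl]methyl}phenyl)butane-1,3-dione | CCOC(=C)c1c(OCc2ccccc2)cc(OCc2ccccc2)cc1C(C(C)=O)C(=O)c1c(OCc2ccccc2)cc(OCc2ccccc2)cc1Cc1cc(OCc2ccccc2)cc(=O)o1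
F4 | step 11 | 2-[2-acetyl-3,5-bis(benzyloxy)phenyl]-1-(2,4-bis(benzyloxy)-6-{[4-(benzyloxy)-2-oxo-2H-pyran-6-yl]methyl}phenyl)butane-1,3-dione | CC(=O)c1c(OCc2ccccc2)cc(OCc2ccccc2)cc1C(C(C)=O)C(=O)c1c(OCc2ccccc2)cc(OCc2ccccc2)cc1Cc1cc(OCc2ccccc2)cc(=O)o1
F5 | step 9 | 3-[3,5-bis(benzyloxy)phenyl]-4-(2,4-bis(benzyloxy)-6-{[4-(benzyloxy)-2-oxo-2H-pyran-6-yl]methyl}phenyl)-4-hydroxybutan-2-one | CC(=O)C(c1cc(OCc2ccccc2)cc(OCc2ccccc2)c1)C(O)c1c(OCc2ccccc2)cc(OCc2ccccc2)cc1Cc1cc(OCc2ccccc2)cc(=O)o1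
F0 | step 12 | none | none
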